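**Late times.** When you come at 30 s, each flask has had 5.17 half-lives of the starting material, at 5.8 s each, by its change into the intermediate, so that step leaves 2.73% of it.

| flask | starting material | first nucleophile | second nucleophile | protic impurity | time |
|---|---|---|---|---|---|
| green | 0.25 M | 0.250 M | 1.25 M | 0.0500 M | 30 s |
| grey | 0.25 M | 0.500 M | 1.25 M | 0.0500 M | 30 s |
| red | 0.25 M | 1.00 M | 1.25 M | 0.0500 M | 30 s |

- which of these there is most of at the end, counted by the starting material in it, green (intermediate / starting material / other capture product / target)
- which of these there is most of at the end, counted by the starting material in it, grey (intermediate / starting material / other capture product / target)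
- which of these there is most of at the end, counted by the starting material in it, red (intermediate / starting material / other capture product / target)
- the largest of these amounts at the end, in percent of the starting material charged, green
- the largest of these amounts at the end, in percent of the starting material charged, grey
- the largest of these amounts at the end, in percent of the starting material charged, red

- a species is counted by the starting material in it: one homo dimer counts as two
- for a step with 2 of a species take k times the square, and two of it per event
- run time (green): 30 s

**What passes.** By the opening rates, 86.0% of the starting material goes to the intermediate: that change runs at 0.12 s⁻¹, faster than quenching by protic impurity, 0.0105 s⁻¹, and dimer formation, 0.00900 s⁻¹, together. Don't wait for the intermediate. In green its capture half-lives are 0.087 s and 0.073 s, far shorter than the life of its source, so I reckon it as a low-level steady state, used about as fast as it is made.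

**Capture ratio.** Watch one thing: 32 M⁻¹ s⁻¹ times [first nucleophile] over 7.6 M⁻¹ s⁻¹ times [second nucleophile], the rate to target over the rate to other capture product, which as charged is 1.68 in grey. Green opens at 0.842, red at 3.37.

**The drift.** But it falls. In green, at that share, 0.215 M passes through, a larger fraction of the first nucleophile, charged at 0.250 M, than of the second at 1.25 M. Spent at the opening split, that brings green to 0.564, grey to 1.31, red to 2.93.

**Expect this.** Splitting what passes by the mean of opening and closing ratios, I expect other capture product at 50.5% in green, and target at 51.6% in grey and 65.3% in red. Leave the weighed nucleophiles alone: the ratio opens below one in green and above it in grey.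

**The result.** The forecast says other capture product at 51.6% in green, target at 53.1% in grey and target at 67.2% in red, each above mine, holding that the intermediate “stays at steady state and is negligible”. The flasks give other capture product at 51.5% in green, target at 53.0% in grey and target at 67.0% in red. In green the two capture products together hold 88.2%, more than my 86.0%.

    first nucleophile + intermediate → target (k1 = 32 M⁻¹ s⁻¹)
    second nucleophile + intermediate → other capture product (k2 = 7.6 M⁻¹ s⁻¹)
    starting material → intermediate (k3 = 0.12 s⁻¹)
    starting material + protic impurity → quenched substrate (k4 = 0.21 M⁻¹ s⁻¹)
    2 starting material → homo dimer (k5 = 0.018 M⁻¹ s⁻¹)

**Neighbour flask.** Take grey with the first nucleophile cut to 0.20 M. The capture ratio, 1.68 in grey, opens at 0.674 in this neighbour and drifts to 0.426. The same reckoning gives other capture product 55.5% and target 30.5%. The neighbour holds 56.5% and 31.7%. The two products end level at 0.342 M of first nucleophile, where the ratio as charged is 1.15.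

The numbers were chosen freely; the rest is arithmetic.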